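## Retrosynthetic overview

- The strategy rests on the C5–C6 bond of the 14-membered carbocycle. C5 is a CH2 allylic to the E C3=C4 alkene, and C6 is the CH2 on the C7–C8 oxirane. Cutting this bond gives a C5 allyl phenyl sulfone carbanion and a primary C6 bromide beside the intact oxirane.
- The oxirane comes from a Katsuki–Sharpless epoxidation of the C6 allylic alcohol. The sulfone is carried as a phenyl sulfide and oxidised only after the Grignard, NaH and i-Bu2AlH steps.
- The 2,5-dihydrofuran (O, C2, C1, C15, C16, with C17 on C15) comes from an α-hydroxy ketone (C2–OH, C1=O) and a phosphonoacrylate. The ketone comes from a C14 Grignard reagent and a C1 aldehyde.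
- C1–C5 derive from D-glyceraldehyde acetonide (source of C2) and a propionate ylide, and C6–C13 from geraniol. C14, which none of these pieces holds, is grafted with a silylmethyl Grignard reagent.
- Ring order: dihydrofuran, then oxirane, then the 14-membered carbocycle.

Key step: step 23

Remark on the chemistry: cembrane numbering is used for seco and cyclic compounds (C1=C15 dihydrofuran alkene, C2 ring OCH, C16 ring OCH2, C17 exocyclic CH2O, C7–C8 oxirane). It is assumed that the C1 carbinol epimers and the C5 sulfone epimers need no separation, since both centres are erased later.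

## Route

Step 1
Reactants: 1 (R)-2,3-O-isopropylidene-D-glyceraldehyde; 2 ethyl 2-(triphenylphosphoranylidene)propanoate
Product: 3 ethyl (2E)-3-[(4S)-2,2-dimethyl-1,3-dioxolan-4-yl]-2-methylprop-2-enoate
Conditions: CH2Cl2, 0 °C to rt
Reagents that add atoms: none
Why: Wittig olefination with an α-methyl ester-stabilised ylide in an aprotic solvent should give the E trisubstituted enoate, brings in C4, its methyl group and C5, and does not touch the oxygen-bearing centre that becomes C2.

Step 2
Reactants: 3 enoate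
Product: 4 (2E)-3-[(4S)-2,2-dimethyl-1,3-dioxolan-4-yl]-2-methylprop-2-en-1-ol
Conditions: i-Bu2AlH (2.2 equiv), CH2Cl2, −78 °C
Reagents that add atoms: none
Why: Twofold 1,2-hydride reduction of the conjugated ester by i-Bu2AlH at low temperature should stop at the allylic alcohol without harm to the acetonide or the alkene geometry.

Step 3
Reactants: 4 allylic alcohol
Product: 5 (4S)-2,2-dimethyl-4-[(1E)-2-methyl-3-(phenylsulfanyl)prop-1-en-1-yl]-1,3-dioxolane
Conditions: PhSSPh, n-Bu3P, THF, 0 °C to rt
Reagents that add atoms: diphenyl disulfide, c1ccccc1SSc1ccccc1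
Why: Hata thioetherification, in which the alkoxyphosphonium ion is displaced by thiophenolate in an SN2 step at the primary allylic C5, places sulfur as a non-acidic sulfide that will pass the Grignard, NaH and i-Bu2AlH steps where a sulfone would be deprotonated.

Step 4
Reactants: 5 sulfide acetonide
Product: 6 (2S,3E)-4-methyl-5-(phenylsulfanyl)pent-3-ene-1,2-diol
Conditions: AcOH–H2O (4:1), rt
Reagents that add atoms: none
Why: Acid-catalysed acetal hydrolysis under weakly acidic conditions should free the 1,2-diol without ionising the allylic C2–O bond, so that C2 keeps its configuration.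

Step 5
Reactants: 6 diol
Product: 7 (2S,3E)-4-methyl-5-(phenylsulfanyl)-1,2-bis(triethylsilyloxy)pent-3-ene
Conditions: Et3SiCl (2.4 equiv), imidazole, CH2Cl2, 0 °C
Reagents that add atoms: chlorotriethylsilane, CC[Si](Cl)(CC)CC
Why: Imidazole-promoted silylation covers both hydroxyl groups and prepares their differentiation in the next step.

Step 6
Reactants: 7 bis(triethylsilyl) ether
Product: 8 (2S,3E)-4-methyl-5-(phenylsulfanyl)-2-(triethylsilyloxy)pent-3-enal (C1 aldehyde)
Conditions: (COCl)2, DMSO, CH2Cl2, −78 to −40 °C; Et3N, −78 to −20 °C; used at once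
Reagents that add atoms: none
Why: Swern oxidation applied to a bis(triethylsilyl) ether cleaves and oxidises only the unhindered primary silyl ether, which saves a separate deprotection, and the low temperature together with allylic 1,3-strain from the C4 methyl group (C2–H held in the alkene plane) should keep the α-silyloxy aldehyde from enolising.

Step 7
Reactants: 9 geraniol
Product: 10 geranyl tert-butyldimethylsilyl ether
Conditions: t-BuMe2SiCl, imidazole, CH2Cl2, rt
Reagents that add atoms: tert-butylchlorodimethylsilane, CC(C)(C)[Si](C)(C)Cl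
Why: Standard silylation gives a C6 ether that is stable to organomagnesium reagents, hydrides and NaH and is graded in acid lability between the triethylsilyl and the tert-butyldiphenylsilyl ethers used elsewhere.

Step 8
Reactants: 10 geranyl silyl ether
Product: 11 (2E,6E)-8-(tert-butyldimethylsilyloxy)-2,6-dimethylocta-2,6-dien-1-ol
Conditions: SeO2 (0.1 equiv), t-BuOOH, salicylic acid (cat.), CH2Cl2, 0 °C to rt; then NaBH4, MeOH, 0 °C
Reagents that add atoms: tert-butyl hydroperoxide, CC(C)(C)OO (terminal oxygen source, relayed by selenium dioxide, O=[Se]=O)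
Why: Selenium dioxide allylic oxidation (ene reaction, then 2,3-sigmatropic shift) attacks the more electron-rich distal trisubstituted alkene and, by its known preference, the E methyl group that becomes C13, while NaBH4 returns any over-oxidised enal to 11.

Step 9
Reactants: 11 allylic alcohol
Product: 12 (2E,6E)-8-bromo-1-(tert-butyldimethylsilyloxy)-3,7-dimethylocta-2,6-diene
Conditions: CBr4, PPh3, CH2Cl2, 0 °C
Reagents that add atoms: carbon tetrabromide, BrC(Br)(Br)Br
Why: Appel bromination converts the primary allylic alcohol by SN2 displacement under neutral conditions, without allylic transposition or loss of the silyl ether.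

Step 10
Reactants: 12 allylic bromide; 13 (chloromethyl)(isopropoxy)dimethylsilane
Product: 15 (3E,7E)-9-(tert-butyldimethylsilyloxy)-1-(isopropoxydimethylsilyl)-3,7-dimethylnona-3,7-diene, via silylmethyl Grignard reagent 14 (not isolated)
Conditions: 13, Mg, THF, rt; then 12, Li2CuCl4 (3 mol %), THF, 0 °C
Reagents that add atoms: magnesium, [Mg] (its atom stays only in 14)
Why: Copper-catalysed Grignard cross-coupling of a primary allylic bromide under cuprate-type conditions (Li2CuCl4, THF, excess Grignard reagent) should take place at the α carbon C13 and adds C14 as a silylmethyl group, the one skeletal carbon that the other building blocks do not supply.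

Step 11
Reactants: 15 alkoxysilane
Product: 16 (3E,7E)-9-(tert-butyldimethylsilyloxy)-3,7-dimethylnona-3,7-dien-1-ol
Conditions: 30 % H2O2, KHCO3, THF–MeOH, rt
Reagents that add atoms: hydrogen peroxide, OO
Why: Tamao–Fleming oxidation replaces C–Si by C–OH through peroxide attack on silicon and a 1,2-shift, and the fluoride-free variant spares the silyl ether and the alkenes.

Step 12
Reactants: 16 homoallylic alcohol
Product: 17 (2E,6E)-9-bromo-1-(tert-butyldimethylsilyloxy)-3,7-dimethylnona-2,6-diene
Conditions: CBr4, PPh3, CH2Cl2, 0 °C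
Reagents that add atoms: carbon tetrabromide, BrC(Br)(Br)Br
Why: Appel bromination of an unhindered primary alcohol is a clean SN2 process that leaves both E alkenes and the silyl ether unchanged.

Step 13
Reactants: 17 homoallylic bromide; 8 C1 aldehyde
Product: 19 (2E,4S,8E,12E)-14-(tert-butyldimethylsilyloxy)-2,8,12-trimethyl-1-(phenylsulfanyl)-4-(triethylsilyloxy)tetradeca-2,8,12-trien-5-ol (epimers at the carbinol C1), via C14 Grignard reagent 18 (not isolated)
Conditions: 17, Mg, THF, 35 °C; then 8, THF, −78 °C; cold aqueous quench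
Reagents that add atoms: magnesium, [Mg] (its atom stays only in 18)
Why: Grignard formation from the primary homoallylic bromide and 1,2-addition to the aldehyde form C14–C1, the carbinol centre arises as an epimer mixture that is of no consequence because step 14 removes it, and the cold quench prevents silyl migration from the C2 oxygen to the C1 oxygen.

Step 14
Reactants: 19 carbinol
Product: 20 (2E,4S,8E,12E)-14-(tert-butyldimethylsilyloxy)-2,8,12-trimethyl-1-(phenylsulfanyl)-4-(triethylsilyloxy)tetradeca-2,8,12-trien-5-one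
Conditions: Dess–Martin periodinane, NaHCO3, CH2Cl2, 0 °C to rt
Reagents that add atoms: none
Why: Dess–Martin oxidation under bicarbonate buffer is neutral, tolerates aryl sulfides, silyl ethers and alkenes, and should give the C1 ketone without enolisation at C2.

Step 15
Reactants: 20 α-silyloxy ketone
Product: 21 (2E,4S,8E,12E)-14-(tert-butyldimethylsilyloxy)-4-hydroxy-2,8,12-trimethyl-1-(phenylsulfanyl)tetradeca-2,8,12-trien-5-one
Conditions: PPTS (0.1 equiv), MeOH–CH2Cl2, 0 °C
Reagents that add atoms: none
Why: Acid-catalysed methanolysis exploits the far greater lability of a triethylsilyl over a tert-butyldimethylsilyl ether, so that only the C2 oxygen is freed under conditions too mild for a ketol shift.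

Step 16
Reactants: 21 α-hydroxy ketone; 22 ethyl 2-(diethoxyphosphoryl)acrylate
Product: 24 ethyl (5S)-4-[(3E,7E)-9-(tert-butyldimethylsilyloxy)-3,7-dimethylnona-3,7-dien-1-yl]-5-[(1E)-2-methyl-3-(phenylsulfanyl)prop-1-en-1-yl]-2,5-dihydrofuran-3-carboxylate, via oxa-Michael phosphonate carbanion 23 (not isolated)
Conditions: NaH (1.05 equiv) added to 21 and 22 (1.2 equiv), THF, −20 °C to rt
Reagents that add atoms: sodium hydride, [Na+].[H-] (its sodium stays only in 23)
Why: Tandem oxa-Michael addition and intramolecular Horner–Wadsworth–Emmons olefination is a known route from α-hydroxy ketones to 2,5-dihydrofuran-3-carboxylates, in which the C2 alkoxide adds to the doubly activated acrylate (O–C16), the phosphonate carbanion closes on the C1 ketone (C15=C1, five-membered ring), and C2 keeps its C–O bond and thus its configuration provided the alkoxide is trapped as it forms.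

Step 17
Reactants: 24 dihydrofuran ester
Product: 25 {(5S)-4-[(3E,7E)-9-(tert-butyldimethylsilyloxy)-3,7-dimethylnona-3,7-dien-1-yl]-5-[(1E)-2-methyl-3-(phenylsulfanyl)prop-1-en-1-yl]-2,5-dihydrofuran-3-yl}methanol
Conditions: i-Bu2AlH (2.5 equiv), CH2Cl2, −78 °C
Reagents that add atoms: none
Why: 1,2-Hydride reduction of the conjugated ester with i-Bu2AlH gives the C17 allylic alcohol and leaves the sulfide, silyl ether and ring ether alone.

Step 18
Reactants: 25 C17 alcohol
Product: 26 the C17 tert-butyldiphenylsilyl ether of 25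
Conditions: t-BuPh2SiCl, imidazole, CH2Cl2, rt
Reagents that add atoms: tert-butylchlorodiphenylsilane, CC(C)(C)[Si](Cl)(c1ccccc1)c1ccccc1
Why: Silylation blocks the second allylic alcohol before the directed epoxidation with a group that has no acidic or electrophilic site for the later carbanion and outlasts the acidic release of the C6 hydroxyl group.

Step 19
Reactants: 26 sulfide
Product: 28 the C5 phenyl sulfone of 26 (C6 OTBS, C17 OTBDPS), via allyl sulfoxide 27 (not isolated)
Conditions: (NH4)6Mo7O24·4H2O (10 mol %), 30 % H2O2, EtOH, 0 °C to rt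
Reagents that add atoms: hydrogen peroxide, OO
Why: Molybdate-catalysed peroxide oxidation of a sulfide to the sulfone is much faster at sulfur than at unactivated trisubstituted alkenes, as known for prenyl-type sulfides, and it is placed here because no strong base is used before step 23 and because the C6 hydroxyl group, which would direct epoxidation, is still silylated.

Step 20
Reactants: 28 sulfone
Product: 29 the C6 allylic alcohol (C5 sulfone, C17 OTBDPS)
Conditions: PPTS (0.3 equiv), EtOH, rt to 40 °C
Reagents that add atoms: none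
Why: Acid-catalysed ethanolysis distinguishes the two primary allylic silyl ethers, since the tert-butyldiphenylsilyl ether is far more stable to acid than the tert-butyldimethylsilyl ether.

Step 21
Reactants: 29 allylic alcohol
Product: 30 the (7S,8S)-epoxy alcohol, side chain (3E)-6-[(2S,3S)-3-(hydroxymethyl)-2-methyloxiran-2-yl]-3-methylhex-3-en-1-yl
Conditions: Ti(OiPr)4, L-(+)-diethyl tartrate, t-BuOOH (decane), 4 Å molecular sieves, CH2Cl2, −20 °C
Reagents that add atoms: tert-butyl hydroperoxide, CC(C)(C)OO
Why: Katsuki–Sharpless asymmetric epoxidation acts only on the alkene of the one free allylic alcohol, and the L-(+)-tartrate complex delivers oxygen to the face that turns geraniol into (2S,3S)-epoxygeraniol, which sets (7S,8S) under reagent control, the E alkene giving the trans oxirane.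

Step 22
Reactants: 30 epoxy alcohol
Product: 32 seco C5 sulfone C6 bromide, side chain (3E)-6-[(2S,3R)-3-(bromomethyl)-2-methyloxiran-2-yl]-3-methylhex-3-en-1-yl, via epoxy mesylate 31 (not isolated)
Conditions: MsCl, Et3N, CH2Cl2, −20 °C; then LiBr, THF, 0 °C to rt
Reagents that add atoms: lithium bromide, [Li+].[Br-]; methanesulfonyl chloride, CS(=O)(=O)Cl (its atoms stay only in 31)
Why: Mesylation and Finkelstein-type SN2 displacement by bromide at the primary C6 leave both oxirane C–O bonds untouched, so that C7 and C8 keep their configuration (the C7 descriptor becomes R only because bromine raises the rank of C6).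

Step 23
Reactants: 32 seco C5 sulfone C6 bromide
Product: 34 (2S,7S,8S,3E,11E)-17-(tert-butyldiphenylsilyloxy)-2,16:7,8-diepoxy-5-(phenylsulfonyl)cembra-1(15),3,11-triene (C5 epimers), via potassium C5 carbanion 33 (not isolated)
Conditions: 32 (0.001 M in THF), −78 °C; KN(SiMe3)2 (1.02 equiv, toluene solution) dropwise; −78 to −10 °C; pH 7 buffer quench while cold
Reagents that add atoms: potassium bis(trimethylsilyl)amide, C[Si](C)(C)[N-][Si](C)(C)C.[K+] (its potassium stays only in 33)
Why: KN(SiMe3)2 removes a C5 proton, which lies between the sulfonyl group and the C3=C4 alkene and is by far the most acidic in 32, and carbanion 33 displaces bromide at C6 in an intramolecular SN2 reaction that forms C5–C6. The closest known reaction types are the macrocyclising alkylation of allyl sulfone carbanions by ω-halides for 14-membered carbocycles and the alkylation of sulfone carbanions with 2,3-epoxy-1-halides that leaves the oxirane in place. The ring closes in the 14-exo-tet mode, and the two E alkenes, the trans oxirane and the dihydrofuran cut down the free rotors of the chain. C5 becomes a stereocentre without control and both epimers are accepted because step 24 turns it back into CH2, while C2, C7 and C8 are not touched since no bond to them is broken. The step needs α over γ alkylation (charge is held at C5 by sulfur and C3 is screened by the dihydrofuran), attack at C6 rather than C7 (a primary carbon activated by the neighbouring C–O bond against a secondary carbon beside quaternary C8, with weakly Lewis acidic potassium giving the oxirane no help) and ring closure over dimerisation (high dilution). One equivalent of base and a cold quench keep 34 from being deprotonated again, which would let C5 open the oxirane at C7 to a cyclopropane.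

Step 24
Reactants: 34 macrocyclic sulfone
Product: 35 (2S,7S,8S,3E,11E)-17-(tert-butyldiphenylsilyloxy)-2,16:7,8-diepoxycembra-1(15),3,11-triene
Conditions: Pd(PPh3)4 (10 mol %), NaBH4, THF–i-PrOH (4:1), 0 °C to rt
Reagents that add atoms: none
Why: In this palladium-catalysed hydride substitution of an allylic sulfone, zerovalent palladium ionises the C5–S bond of either epimer to a π-allyl complex and borohydride hands hydride to the less hindered C5 terminus, away from the branched and oxygen-bearing C2, so that C3=C4 should stay in place and E, while NaBH4 spares the oxirane that LiBHEt3 would open and avoids the free ambident allyl anion of a dissolving-metal cleavage, which could be protonated at C3 or expel the C2 alkoxide.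

Step 25
Reactants: 35 silyl ether
Product: 36 (2S,7S,8S,3E,11E)-2,16:7,8-diepoxycembra-1(15),3,11-trien-17-ol
Conditions: n-Bu4NF, THF, 0 °C to rt
Reagents that add atoms: none
Why: Fluoride-induced desilylation is driven by the Si–F bond and is neutral enough for the trisubstituted oxirane and the bis-allylic ring ether.

Step 26
Reactants: 36 C17 alcohol
Product: 37 CNP0140293.1, (2S,7S,8S,3E,11E)-17-acetoxy-2,16:7,8-diepoxycembra-1(15),3,11-triene
Conditions: Ac2O, pyridine, DMAP (cat.), CH2Cl2, 0 °C to rt
Reagents that add atoms: acetic anhydride, CC(=O)OC(C)=O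
Why: DMAP-catalysed acetylation of the only hydroxyl group completes the target under mild basic conditions that affect no stereocentre.

## Compound list

1 | (R)-2,3-O-isopropylidene-D-glyceraldehyde | O=C[C@H]1COC(C)(C)O1 | starting material
2 | ethyl 2-(triphenylphosphoranylidene)propanoate | CCOC(=O)C(C)=P(c1ccccc1)(c1ccccc1)c1ccccc1 | starting material
3 | ethyl (2E)-3-[(4S)-2,2-dimethyl-1,3-dioxolan-4-yl]-2-methylprop-2-enoate | CCOC(=O)/C(C)=C/[C@H]1COC(C)(C)O1 | intermediate
4 | (2E)-3-[(4S)-2,2-dimethyl-1,3-dioxolan-4-yl]-2-methylprop-2-en-1-ol | OC/C(C)=C/[C@H]1COC(C)(C)O1 | intermediate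
5 | (4S)-2,2-dimethyl-4-[(1E)-2-methyl-3-(phenylsulfanyl)prop-1-en-1-yl]-1,3-dioxolane | c1ccccc1SC/C(C)=C/[C@H]1COC(C)(C)O1 | intermediate
6 | (2S,3E)-4-methyl-5-(phenylsulfanyl)pent-3-ene-1,2-diol | c1ccccc1SC/C(C)=C/[C@H](O)CO | intermediate
7 | (2S,3E)-4-methyl-5-(phenylsulfanyl)-1,2-bis(triethylsilyloxy)pent-3-ene | c1ccccc1SC/C(C)=C/[C@H](O[Si](CC)(CC)CC)CO[Si](CC)(CC)CC | intermediate
8 | (2S,3E)-4-methyl-5-(phenylsulfanyl)-2-(triethylsilyloxy)pent-3-enal | c1ccccc1SC/C(C)=C/[C@H](O[Si](CC)(CC)CC)C=O | intermediate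
9 | geraniol | CC(C)=CCC/C(C)=C/CO | starting material
10 | geranyl tert-butyldimethylsilyl ether | CC(C)=CCC/C(C)=C/CO[Si](C)(C)C(C)(C)C | intermediate
11 | (2E,6E)-8-(tert-butyldimethylsilyloxy)-2,6-dimethylocta-2,6-dien-1-ol | OC/C(C)=C/CC/C(C)=C/CO[Si](C)(C)C(C)(C)C | intermediate
12 | (2E,6E)-8-bromo-1-(tert-butyldimethylsilyloxy)-3,7-dimethylocta-2,6-diene | BrC/C(C)=C/CC/C(C)=C/CO[Si](C)(C)C(C)(C)C | intermediate
13 | (chloromethyl)(isopropoxy)dimethylsilane | ClC[Si](C)(C)OC(C)C | starting material
14 | [(isopropoxydimethylsilyl)methyl]magnesium chloride | Cl[Mg]C[Si](C)(C)OC(C)C | intermediate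
15 | (3E,7E)-9-(tert-butyldimethylsilyloxy)-1-(isopropoxydimethylsilyl)-3,7-dimethylnona-3,7-diene | CC(C)O[Si](C)(C)CC/C(C)=C/CC/C(C)=C/CO[Si](C)(C)C(C)(C)C | intermediate
16 | (3E,7E)-9-(tert-butyldimethylsilyloxy)-3,7-dimethylnona-3,7-dien-1-ol | OCC/C(C)=C/CC/C(C)=C/CO[Si](C)(C)C(C)(C)C | intermediate
17 | (2E,6E)-9-bromo-1-(tert-butyldimethylsilyloxy)-3,7-dimethylnona-2,6-diene | BrCC/C(C)=C/CC/C(C)=C/CO[Si](C)(C)C(C)(C)C | intermediate
18 | [(3E,7E)-9-(tert-butyldimethylsilyloxy)-3,7-dimethylnona-3,7-dien-1-yl]magnesium bromide | Br[Mg]CC/C(C)=C/CC/C(C)=C/CO[Si](C)(C)C(C)(C)C | intermediate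
19 | (2E,4S,8E,12E)-14-(tert-butyldimethylsilyloxy)-2,8,12-trimethyl-1-(phenylsulfanyl)-4-(triethylsilyloxy)tetradeca-2,8,12-trien-5-ol (C1 epimers) | c1ccccc1SC/C(C)=C/[C@H](O[Si](CC)(CC)CC)C(O)CC/C(C)=C/CC/C(C)=C/CO[Si](C)(C)C(C)(C)C | intermediate
20 | (2E,4S,8E,12E)-14-(tert-butyldimethylsilyloxy)-2,8,12-trimethyl-1-(phenylsulfanyl)-4-(triethylsilyloxy)tetradeca-2,8,12-trien-5-one | c1ccccc1SC/C(C)=C/[C@H](O[Si](CC)(CC)CC)C(=O)CC/C(C)=C/CC/C(C)=C/CO[Si](C)(C)C(C)(C)C | intermediate
21 | (2E,4S,8E,12E)-14-(tert-butyldimethylsilyloxy)-4-hydroxy-2,8,12-trimethyl-1-(phenylsulfanyl)tetradeca-2,8,12-trien-5-one | c1ccccc1SC/C(C)=C/[C@H](O)C(=O)CC/C(C)=C/CC/C(C)=C/CO[Si](C)(C)C(C)(C)C | intermediate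
22 | ethyl 2-(diethoxyphosphoryl)acrylate | C=C(C(=O)OCC)P(=O)(OCC)OCC | starting material
23 | sodium carbanion of the C2–O–C16 oxa-Michael adduct (C15 bears CO2Et and PO(OEt)2) | c1ccccc1SC/C(C)=C/[C@H](OC[C-](C(=O)OCC)P(=O)(OCC)OCC)C(=O)CC/C(C)=C/CC/C(C)=C/CO[Si](C)(C)C(C)(C)C.[Na+] | intermediate
24 | ethyl (5S)-4-[(3E,7E)-9-(tert-butyldimethylsilyloxy)-3,7-dimethylnona-3,7-dien-1-yl]-5-[(1E)-2-methyl-3-(phenylsulfanyl)prop-1-en-1-yl]-2,5-dihydrofuran-3-carboxylate | c1ccccc1SC/C(C)=C/[C@@H]1OCC(C(=O)OCC)=C1CC/C(C)=C/CC/C(C)=C/CO[Si](C)(C)C(C)(C)C | intermediate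
25 | C17 alcohol from 24, (2S), C5 SPh, C6 OTBS | c1ccccc1SC/C(C)=C/[C@@H]1OCC(CO)=C1CC/C(C)=C/CC/C(C)=C/CO[Si](C)(C)C(C)(C)C | intermediate
26 | C17 tert-butyldiphenylsilyl ether, (2S), C5 SPh, C6 OTBS | c1ccccc1SC/C(C)=C/[C@@H]1OCC(CO[Si](c2ccccc2)(c2ccccc2)C(C)(C)C)=C1CC/C(C)=C/CC/C(C)=C/CO[Si](C)(C)C(C)(C)C | intermediate
27 | C5 phenyl sulfoxide of 26 (epimers at sulfur) | O=S(c1ccccc1)C/C(C)=C/[C@@H]1OCC(CO[Si](c2ccccc2)(c2ccccc2)C(C)(C)C)=C1CC/C(C)=C/CC/C(C)=C/CO[Si](C)(C)C(C)(C)C | intermediate
28 | C5 phenyl sulfone, (2S), C6 OTBS, C17 OTBDPS | O=S(=O)(c1ccccc1)C/C(C)=C/[C@@H]1OCC(CO[Si](c2ccccc2)(c2ccccc2)C(C)(C)C)=C1CC/C(C)=C/CC/C(C)=C/CO[Si](C)(C)C(C)(C)C | intermediate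
29 | C5 phenyl sulfone, (2S), C6 OH, C17 OTBDPS | O=S(=O)(c1ccccc1)C/C(C)=C/[C@@H]1OCC(CO[Si](c2ccccc2)(c2ccccc2)C(C)(C)C)=C1CC/C(C)=C/CC/C(C)=C/CO | intermediate
30 | (2S,7S,8S)-epoxy alcohol, C5 sulfone, C17 OTBDPS | O=S(=O)(c1ccccc1)C/C(C)=C/[C@@H]1OCC(CO[Si](c2ccccc2)(c2ccccc2)C(C)(C)C)=C1CC/C(C)=C/CC[C@]2(C)O[C@H]2CO | intermediate
31 | (2S,7S,8S)-epoxy C6 mesylate | O=S(=O)(c1ccccc1)C/C(C)=C/[C@@H]1OCC(CO[Si](c2ccccc2)(c2ccccc2)C(C)(C)C)=C1CC/C(C)=C/CC[C@]2(C)O[C@H]2COS(C)(=O)=O | intermediate
32 | seco C5 sulfone C6 bromide, (2S,7R,8S) by descriptor, same spatial oxirane as 30 | O=S(=O)(c1ccccc1)C/C(C)=C/[C@@H]1OCC(CO[Si](c2ccccc2)(c2ccccc2)C(C)(C)C)=C1CC/C(C)=C/CC[C@]2(C)O[C@H]2CBr | intermediate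
33 | potassium C5 carbanion of 32 | [K+].O=S(=O)(c1ccccc1)[CH-]/C(C)=C/[C@@H]1OCC(CO[Si](c2ccccc2)(c2ccccc2)C(C)(C)C)=C1CC/C(C)=C/CC[C@]2(C)O[C@H]2CBr | intermediate
34 | (2S,7S,8S,3E,11E)-17-(tert-butyldiphenylsilyloxy)-2,16:7,8-diepoxy-5-(phenylsulfonyl)cembra-1(15),3,11-triene (C5 epimers) | CC(C)(C)[Si](c1ccccc1)(c1ccccc1)OCC1=C2CC/C(C)=C/CC[C@]3(C)O[C@H]3CC(S(=O)(=O)c3ccccc3)/C(C)=C/[C@@H]2OC1 | intermediate
35 | (2S,7S,8S,3E,11E)-17-(tert-butyldiphenylsilyloxy)-2,16:7,8-diepoxycembra-1(15),3,11-triene | CC(C)(C)[Si](c1ccccc1)(c1ccccc1)OCC1=C2CC/C(C)=C/CC[C@]3(C)O[C@H]3CC/C(C)=C/[C@@H]2OC1 | intermediate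
36 | (2S,7S,8S,3E,11E)-2,16:7,8-diepoxycembra-1(15),3,11-trien-17-ol | OCC1=C2CC/C(C)=C/CC[C@]3(C)O[C@H]3CC/C(C)=C/[C@@H]2OC1 | intermediate
37 | CNP0140293.1, (2S,7S,8S,3E,11E)-17-acetoxy-2,16:7,8-diepoxycembra-1(15),3,11-triene | CC(=O)OCC1=C2CC/C(C)=C/CC[C@]3(C)O[C@H]3CC/C(C)=C/[C@@H]2OC1 | target

## Step count and risks

Total step count: 26.
Longest linear sequence: 20 steps (steps 1–6 and 13–26). The geraniol branch, steps 7–12 and 13–26, is equally long.

**Step 23 (macrocyclisation).**
- Three things may go wrong. Intermolecular alkylation may outrun ring closure. Proton transfer from the cyclised sulfone to unreacted carbanion may be followed by attack of C5 on C7 with opening of the oxirane. Bromophilic attack may fragment the oxirane.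
- The fallback sets out from sulfone 28 and comes back at macrocyclic sulfone 34. A removable ester makes the C5 nucleophile softer and leaves the cyclised product without an acidic C5–H.
- Compound 28 is deprotonated with LiN(SiMe3)2 (two equivalents, THF, −78 °C) and C-acylated with allyl chloroformate to the allyl α-sulfonyl ester F1.
- PPTS in EtOH frees the C6 allylic alcohol F2.
- Katsuki–Sharpless epoxidation with L-(+)-diethyl tartrate gives the epoxy alcohol F3.
- MsCl and Et3N, then LiBr, give the epoxy bromide F4.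
- Cs2CO3 in DMF under high dilution closes the same C5–C6 bond to the macrocyclic α-sulfonyl ester F5. Its quaternary C5 cannot be deprotonated toward the oxirane.
- Pd(PPh3)4 and morpholine remove the allyl group, and the α-sulfonyl carboxylic acid loses CO2 on gentle warming to give 34.

**Step 24 (desulfonylation).**
- Three things may go wrong. Hydride may be delivered to C3, which shifts the alkene to C4=C5. Ionisation of the hindered secondary sulfone may be sluggish. Liberated borane may hydroborate an alkene.
- The fallback sets out from 34 and comes back at 35, and it leaves the π-allyl manifold altogether. It is a single-electron reductive cleavage with sodium amalgam, Na(Hg), and Na2HPO4 buffer in MeOH–THF at −20 °C.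
- The allyl anion is protonated by the solvent as it forms. Any positional alkene isomer is removed on AgNO3-impregnated silica.
- No new compound arises on this path (F0).

**Step 16 (dihydrofuran annulation).**
- Three things may go wrong. Enediolate formation before O-alkylation may erode the C2 configuration. The same enediolate may shift the ketol toward the conjugated C2 ketone. Retro-oxa-Michael cleavage may compete with the olefination.
- The fallback sets out from ketone 20 and comes back at ester 24. It removes the carbonyl group before any base is used.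
- Petasis methylenation (Cp2TiMe2, toluene, 70 °C) gives the 1,1-disubstituted alkene F6.
- PPTS in MeOH frees the bis-allylic alcohol F7, which has no enolisable neighbour.
- NaH and ethyl 2-(bromomethyl)acrylate in THF at 0 °C give the ether F8.
- Ring-closing metathesis with the second-generation Hoveyda–Grubbs catalyst in toluene at 80 °C joins the two methylene carbons' parent atoms C1 and C15, with loss of ethene, to give 24.

## Further compounds

F1 | step 23 | allyl ester at C5 of sulfone 28 (C5 epimers), C6 OTBS, C17 OTBDPS | C=CCOC(=O)C(S(=O)(=O)c1ccccc1)/C(C)=C/[C@@H]1OCC(CO[Si](c2ccccc2)(c2ccccc2)C(C)(C)C)=C1CC/C(C)=C/CC/C(C)=C/CO[Si](C)(C)C(C)(C)C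
F2 | step 23 | C6 allylic alcohol of F1 | C=CCOC(=O)C(S(=O)(=O)c1ccccc1)/C(C)=C/[C@@H]1OCC(CO[Si](c2ccccc2)(c2ccccc2)C(C)(C)C)=C1CC/C(C)=C/CC/C(C)=C/CO
F3 | step 23 | (7S,8S)-epoxy alcohol of F2 | C=CCOC(=O)C(S(=O)(=O)c1ccccc1)/C(C)=C/[C@@H]1OCC(CO[Si](c2ccccc2)(c2ccccc2)C(C)(C)C)=C1CC/C(C)=C/CC[C@]2(C)O[C@H]2CO
F4 | step 23 | epoxy C6 bromide of F3 | C=CCOC(=O)C(S(=O)(=O)c1ccccc1)/C(C)=C/[C@@H]1OCC(CO[Si](c2ccccc2)(c2ccccc2)C(C)(C)C)=C1CC/C(C)=C/CC[C@]2(C)O[C@H]2CBr
F5 | step 23 | macrocyclic C5 sulfone C5 allyl ester (C5 epimers) | CC(C)(C)[Si](c1ccccc1)(c1ccccc1)OCC1=C2CC/C(C)=C/CC[C@]3(C)O[C@H]3CC(C(=O)OCC=C)(S(=O)(=O)c3ccccc3)/C(C)=C/[C@@H]2OC1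
F0 | step 24 | none | none
F6 | step 16 | C1 methylidene analogue of ketone 20, (2S), C2 OTES | c1ccccc1SC/C(C)=C/[C@H](O[Si](CC)(CC)CC)C(=C)CC/C(C)=C/CC/C(C)=C/CO[Si](C)(C)C(C)(C)C
F7 | step 16 | (2S)-bis-allylic alcohol from F6 | c1ccccc1SC/C(C)=C/[C@H](O)C(=C)CC/C(C)=C/CC/C(C)=C/CO[Si](C)(C)C(C)(C)C
F8 | step 16 | 2-(ethoxycarbonyl)allyl ether of F7 | c1ccccc1SC/C(C)=C/[C@H](OCC(=C)C(=O)OCC)C(=C)CC/C(C)=C/CC/C(C)=C/CO[Si](C)(C)C(C)(C)C
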